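You put two questions to me, the row of [left-handed product] for violet, grey and red and how that row runs.

| setting | west | north-east | violet | grey | red |
|---|---|---|---|---|---|
| left-handed substrate | 0.050 M | 0.050 M | 0.050 M | 0.050 M | 0.050 M |
| right-handed substrate | 0.050 M | 0.050 M | 0.050 M | 0.050 M | 0.050 M |
| partner | 0.65 equiv | 2.4 equiv | 1.20 equiv | 2.00 equiv | 3.00 equiv |
| remark | run made earlier | run made earlier |  |  |  |
| time |  |  | 40 min | 40 min | 40 min |

- west (time / min: left-handed product / %, left-handed substrate / %): 3.00: 21.3, 32.4; 6.00: 20.9, 33.4; 8.00: 21.2, 33.6; 12.0: 21.3, 34.0; 15.0: 21.0, 34.1; 20.0: 20.9, 33.9
- north-east (time / min: left-handed product / %, left-handed substrate / %): 1.00: 50.6, 1.5; 3.00: 52.8, 0; 6.00: 53.1, 0; 8.00: 53.2, 0; 12.0: 53.3, 0.1; 15.0: 52.8, 0; 20.0: 52.9, 0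

(scatter of a reading: 0.3 percentage points)

1. [left-handed product] at the end for violet, grey, red, in this order
2. how the row runs (rises, then falls / rises all the way / hardly changes / falls all the way / falls, then rises)

- partner is single-handed; left-handed substrate and right-handed substrate are mirror images of each other, charged as a racemate, each of them at the stated concentration
- reactions considered so far: left-handed substrate <-> right-handed substrate; partner + left-handed substrate -> left-handed product; partner -> decomposition product; partner + right-handed substrate -> right-handed product
- "hardly changes" means that all values lie within two and a half points (for a concentration: within two and a half percent of the largest)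
- the handed part of partner does not stay in what it makes, so the products of the two hands are mirror images too

I started from the west run. Each hand is lost at a rate proportional to [partner] times its own concentration, so dividing the two rates removes [partner], and the quotient integrates in closed form. At 15.0 min, west read 21.0% left-handed product and 34.1% left-handed substrate. Taking the right-handed substrate as equal, the balance left 10.8% right-handed product. Each hand was charged as half of the total, so the logarithms of the fractions left gave a reading of 2.24. This is the selectivity factor: the power to which the fraction of right-handed substrate left must be raised to give the fraction of left-handed substrate left, as long as the hands do not interconvert.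

With half of the right-handed substrate gone, that rule needed 1.29 equiv of partner, more than violet's 1.20 equiv. So I put violet, where partner is the limiting reagent, a little under 0.0394 M. Grey's 2.00 equiv just covers both hands, and there the rule alone stops at 0.050 M. North-east, at 53.2%, had already gone past half, so I expected grey and red above that figure, but I could not separate them.

The forecast said 0.038 M, 0.055 M and 0.052 M, so rises, then falls, on the ground that a “large excess finishes quickly”.

The flasks gave 0.0376 M, 0.0557 M and 0.0519 M, so rises, then falls, turning at 2.0 equiv.

    left-handed substrate ⇌ right-handed substrate (k = 0.00352 s⁻¹)
    partner + left-handed substrate → left-handed product (k = 1.45 M⁻¹ s⁻¹)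
    partner → decomposition product (k = 1.66 × 10⁻⁵ s⁻¹)
    partner + right-handed substrate → right-handed product (k = 0.656 M⁻¹ s⁻¹)

Violet ended with partner at 0% and 0.0376 M of left-handed product, against 0.0600 M for the same flask without the right-handed step, because right-handed substrate took its share of partner. Violet's 22.4% of right-handed product, put through the selectivity factor, gave 0.0367 M of left-handed product against that simulated 0.0376 M. The same line on red's 48.1% of right-handed product gave 0.0500 M, and red held 0.0519 M.

The data stem from a simulated flask for substances that don't exist; scatter was added.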